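This flask holds 1.15 M of starting material and partner together, more than its 0.920 M of second substrate.

starting material 0.46 M (fed, over 12 min); partner 0.690 M; second substrate 0.920 M; time 15 d

    partner ⇌ dormant form (K1 = 0.58, k1 = 1.25 × 10⁻⁴ /s)
    second substrate + target ⇌ idle adduct, settled at all times (K2 = 0.511 /M)
    second substrate + partner → second product (k3 = 5.26 × 10⁻⁴ /M/s)
    starting material + second substrate → cross product (k4 = 8.60 × 10⁻⁴ /M/s)
    starting material + partner ⇌ target (K5 = 17 /M, k5 = 5.56 × 10⁻⁴ /M/s)

- for target the idle adduct is counted in
- the reaction counts as stopped when no species that holds the starting material changes by six tenths of a point or more over the second half of the time
- run time (flask): 15 d

- at 15 d, what has stopped the reaction, if anything has (the partner has run out first / all of the starting material has reacted / forward and back rates have come level / it is still moving)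
- the target standing at 15 d, as a percentage of the starting material charged
- the cross product standing at 15 d, as a percentage of the starting material charged

I began by turning the constants into times. A bimolecular constant multiplied by its co-reactant's concentration is a pseudo-first-order constant, and that gives a half-life at the charged amounts:

second substrate by step 3: 0.53 h
the same by step 4, the whole feed counted as present: 0.49 h
starting material by step 5, forward rate: 0.50 h

The feed lasts 12 min, shorter than these half-lives, and each of them is short against the 15 d of the run. So I expected the second substrate to be the limiting reagent and to be consumed early. Steps 3 and 4 run one way, and each removes one second substrate with one partner or one starting material. That led me to the quantity I carried: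

surplus = 0.46 M + 0.690 M − 0.920 M = 0.230 M

The surplus, the charged starting material and partner that the charged second substrate cannot remove, should remain at the end as [starting material] + [partner] + [dormant form] + [target], with target counted once for each of the two it holds, provided neither second substrate nor idle adduct then stands in the flask.

The way back along step 5 has a half-life of 5.89 h, also short against the run. I therefore expected the surplus to rest with forward and back rates level. My reckoning stopped there. The surplus gives the size of the pool, not the yields, and the two rival half-lives of second substrate lie too close to give me a split.

The forecast said forward and back rates have come level, with 8.8% of target and 84% of cross product: “Partner remains, so the reaction ends at equilibrium.”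

The simulation gave forward and back rates have come level, with 8.95% of target and 83.8% of cross product. At 15 d this flask held 0% of its second substrate and 0% of idle adduct, and its pool summed to 0.230 M against the surplus of 0.230 M. The neighbouring flask, charged with 1.7 M of partner, has a surplus of 1.24 M by the same subtraction. At 15 d it also held 0% of its second substrate and 0% of idle adduct, and its pool summed to 1.24 M. In that neighbouring flask cross product stood at 36.6%, and target held the most starting material, at 55.9%.

(The constants used here come from no measurement; the run is a simulation.)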